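**Retrosynthetic overview**

1. Target 34 comes from global hydrogenolysis of the tridecakis(4-methylbenzyl) ether 33.
2. Each interflavan C4–C8 bond is cut to an achiral 2-aryl-4H-chromene and the C8 bromide of the unit below; in the forward sense a nickel/photoredox C4–H arylation through the planar flav-4-yl radical forms the bond and the chiral ligand sets C4.
3. C4 then relays C2/C3 of its ring: top unit by hydroboration anti to the C4 aryl (2,3-trans-3,4-trans); middle unit by epoxidation anti to the aryl, 1,2-hydride shift to the flavan-3-one and hydride delivery anti to the aryl (2,3-trans-3,4-cis); bottom unit by asymmetric hydroboration of the same chromene.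
4. Chromenes come from aryllithium + 5,7-dialkoxycoumarin (flavylium, hydride at C4); the coumarin from 3,5-dialkoxyphenol + ethyl propiolate; the phenol from meta C–H borylation/oxidation of resorcinol bis-ether; the aryl bromides from catechol and resorcinol.
5. Ring order: arene rings A and B, then the pyran ring of each chromene, then the ring C stereocentres of the bottom, middle and top unit in that order.

MBn = 4-methylbenzyl; MBnO = (4-methylbenzyl)oxy.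

Assumption: IpcBH2 from (−)-α-pinene is taken to give the (2S,3R) alcohol 24, by analogy with 1-arylcycloalkenes; if the sense is reversed, the antipodal reagent is used with no other change. The enantiomer of the nickel ligand in each coupling is chosen so that the (4R)/(4S) junctions of 26/31 are formed.

**Step 1**
Reactants: 1 resorcinol
Product: 2 1,3-bis[(4-methylbenzyl)oxy]benzene
Conditions: 4-MeC6H4CH2Br (2.2 equiv), K2CO3, DMF, 60 °C
Reagents that add atoms: 4-methylbenzyl bromide, Cc1ccc(CBr)cc1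
Why: Williamson etherification of both phenols, with the para-methyl group chosen so that no arene C–H of the protecting group is free of an ortho substituent and step 2 can only borylate the resorcinol ring.

**Step 2**
Reactants: 2 1,3-bis[(4-methylbenzyl)oxy]benzene
Product: 4 3,5-bis[(4-methylbenzyl)oxy]phenol, via pinacol arylboronate 3 (not isolated)
Conditions: [Ir(OMe)(cod)]2 (1.5 mol %), dtbpy (3 mol %), B2pin2 (0.6 equiv), THF, 65 °C; then KHSO5 (Oxone, 2KHSO5·KHSO4·K2SO4), acetone/H2O, 0 °C to rt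
Reagents that add atoms: potassium peroxymonosulfate, [K+].[O-]S(=O)(=O)OO
Why: Sterically controlled iridium-catalysed C–H borylation takes the only C–H without an ortho substituent (C5), and one-pot oxidation of the boronate gives the meta-oxygenated phenol (C–H borylation/oxidation).

**Step 3**
Reactants: 4 3,5-bis[(4-methylbenzyl)oxy]phenol; 5 ethyl propiolate
Product: 6 5,7-bis[(4-methylbenzyl)oxy]-2H-chromen-2-one
Conditions: Pd(OAc)2 (5 mol %), NaOAc, HCO2H, rt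
Reagents that add atoms: none
Why: Palladium-catalysed hydroarylation of the alkynoate at one of the two equivalent positions ortho to OH, followed by lactonisation (Trost-type coumarin synthesis), is mild enough for the benzylic ethers.

**Step 4**
Reactants: 7 catechol
Product: 8 1,2-bis[(4-methylbenzyl)oxy]benzene
Conditions: 4-MeC6H4CH2Br (2.2 equiv), K2CO3, DMF, 60 °C
Reagents that add atoms: 4-methylbenzyl bromide, Cc1ccc(CBr)cc1
Why: Williamson etherification of both phenols.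

**Step 5**
Reactants: 8 1,2-bis[(4-methylbenzyl)oxy]benzene
Product: 9 4-bromo-1,2-bis[(4-methylbenzyl)oxy]benzene
Conditions: NBS (1.05 equiv), MeCN, 0 °C to rt, dark
Reagents that add atoms: N-bromosuccinimide, O=C1CCC(=O)N1Br
Why: Electrophilic aromatic bromination para to one alkoxy group, as for veratrole, under ionic conditions that leave the tolyl methyl groups alone.

**Step 6**
Reactants: 9 4-bromo-1,2-bis[(4-methylbenzyl)oxy]benzene; 6 5,7-bis[(4-methylbenzyl)oxy]-2H-chromen-2-one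
Product: 13 2-{3,4-bis[(4-methylbenzyl)oxy]phenyl}-5,7-bis[(4-methylbenzyl)oxy]-4H-chromene, via aryllithium 10 (not isolated), via lithium chromen-2-olate 11 (not isolated), via flavylium tetrafluoroborate 12 (not isolated)
Conditions: n-BuLi (1.05 equiv), THF, −78 °C; 6, −78 °C; HBF4·OEt2 (2.0 equiv), −78 to 0 °C; Hantzsch ester (1.05 equiv), MeCN, 0 °C to rt
Reagents that add atoms: none
Why: Bromine–lithium exchange, 1,2-addition to the coumarin carbonyl and acid-induced loss of water give the flavylium ion (Decker–Fellenberg-type synthesis), and the soft dihydropyridine hydride adds at C4 to give the achiral flav-2-ene (any 2H isomer gives the same radical in step 12 and is removed by crystallisation before step 10).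

**Step 7**
Reactants: 2 1,3-bis[(4-methylbenzyl)oxy]benzene
Product: 16 2,6-bis[(4-methylbenzyl)oxy]phenol, via aryllithium 14 (not isolated), via dimethyl arylboronate 15 (not isolated)
Conditions: n-BuLi (1.1 equiv), THF, 0 °C to rt; B(OMe)3, −78 °C to rt; H2O2 (30 %), AcOH, 0 °C
Reagents that add atoms: hydrogen peroxide, OO
Why: Directed ortho-metalation at the C–H flanked by both ether oxygens, borylation and oxidative C–B to C–O conversion give the pyrogallol pattern.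

**Step 8**
Reactants: 16 2,6-bis[(4-methylbenzyl)oxy]phenol
Product: 18 5-bromo-1,2,3-tris[(4-methylbenzyl)oxy]benzene, via bromophenol 17 (not isolated)
Conditions: NBS (1.0 equiv), MeCN, −20 to 0 °C; then K2CO3, 4-MeC6H4CH2Br (2.5 equiv), 60 °C
Reagents that add atoms: N-bromosuccinimide, O=C1CCC(=O)N1Br; 4-methylbenzyl bromide, Cc1ccc(CBr)cc1
Why: The free phenol directs bromination to its para position (as in syringol), which gives the symmetric 3,4,5-trioxygenated aryl bromide after Williamson etherification in the same pot.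

**Step 9**
Reactants: 18 5-bromo-1,2,3-tris[(4-methylbenzyl)oxy]benzene; 6 5,7-bis[(4-methylbenzyl)oxy]-2H-chromen-2-one
Product: 22 2-{3,4,5-tris[(4-methylbenzyl)oxy]phenyl}-5,7-bis[(4-methylbenzyl)oxy]-4H-chromene, via aryllithium 19 (not isolated), via lithium chromen-2-olate 20 (not isolated), via flavylium tetrafluoroborate 21 (not isolated)
Conditions: n-BuLi (1.05 equiv), THF, −78 °C; 6, −78 °C; HBF4·OEt2 (2.0 equiv), −78 to 0 °C; Hantzsch ester (1.05 equiv), MeCN, 0 °C to rt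
Reagents that add atoms: none
Why: Same sequence as step 6 (bromine–lithium exchange, 1,2-addition, flavylium formation, hydride transfer to C4).

**Step 10**
Reactants: 13 2-{3,4-bis[(4-methylbenzyl)oxy]phenyl}-5,7-bis[(4-methylbenzyl)oxy]-4H-chromene
Product: 24 (2S,3R)-2-{3,4-bis[(4-methylbenzyl)oxy]phenyl}-5,7-bis[(4-methylbenzyl)oxy]chroman-3-ol, via isopinocampheylborane adduct 23 (not isolated)
Conditions: IpcBH2 [from (−)-α-pinene] (1.3 equiv), Et2O/THF, −25 °C; then NaOH, H2O2, 0 °C to rt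
Reagents that add atoms: hydrogen peroxide, OO
Why: Brown asymmetric hydroboration–oxidation of the trisubstituted aryl enol ether puts boron on C3 and hydrogen on C2 in a syn fashion (2,3-trans), the reagent selects the face giving 2S,3R, and oxidation proceeds with retention.

**Step 11**
Reactants: 24 (2S,3R)-2-{3,4-bis[(4-methylbenzyl)oxy]phenyl}-5,7-bis[(4-methylbenzyl)oxy]chroman-3-ol
Product: 25 (2S,3R)-8-bromo-2-{3,4-bis[(4-methylbenzyl)oxy]phenyl}-5,7-bis[(4-methylbenzyl)oxy]chroman-3-ol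
Conditions: NBS (1.05 equiv), CH2Cl2, −78 °C to rt, dark
Reagents that add atoms: N-bromosuccinimide, O=C1CCC(=O)N1Br
Why: Electrophilic aromatic bromination goes to C8, the more accessible of the two activated ring A positions, as known for benzylated catechins.

**Step 12**
Reactants: 13 2-{3,4-bis[(4-methylbenzyl)oxy]phenyl}-5,7-bis[(4-methylbenzyl)oxy]-4H-chromene (2 equiv); 25 (2S,3R)-8-bromo-2-{3,4-bis[(4-methylbenzyl)oxy]phenyl}-5,7-bis[(4-methylbenzyl)oxy]chroman-3-ol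
Product: 26 (2S,3R)-8-[(4R)-2-{3,4-bis(MBnO)phenyl}-5,7-bis(MBnO)-4H-chromen-4-yl]-2-{3,4-bis(MBnO)phenyl}-5,7-bis(MBnO)chroman-3-ol
Conditions: NiBr2·glyme (10 mol %), chiral L [4,4'-diisopropyl-1,1'-diphenyl-4,4',5,5'-tetrahydro-1H,1'H-2,2'-biimidazole] (12 mol %, enantiomer chosen for the 4R configuration of 26), Ir[dF(CF3)ppy]2(dtbbpy)PF6 (2 mol %), K2HPO4 (2 equiv), PhH/MeCN (2:1), blue LEDs, 25 °C
Reagents that add atoms: none
Why: Proposed new method: under irradiation the iridium photocatalyst and the nickel bromide complex generate a bromine atom (or oxidise the enol ether, which then loses the C4 proton), so only the weakest, doubly activated C4–H of 13 (about 76 kcal/mol against about 85 for ArOCH2 and flavan C–H) is homolysed, the planar flav-4-yl radical is captured at its secondary terminus by the aryl–nickel species from oxidative addition of 25, and reductive elimination from trivalent nickel in the chiral bis(imidazoline) pocket forms C4–C8 and sets C4 as R (aryl on the β face), the closest known reactions being dual nickel/photoredox benzylic and allylic C–H arylation with aryl bromides and its enantioselective variant giving 1,1-diarylalkanes.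

**Step 13**
Reactants: 26 (flav-2-ene dimer, upper unit 4R)
Product: 28 (2R,4R)-4-[(2S,3R)-3-hydroxy-2-{3,4-bis(MBnO)phenyl}-5,7-bis(MBnO)chroman-8-yl]-2-{3,4-bis(MBnO)phenyl}-5,7-bis(MBnO)chroman-3-one, via epoxide 27 (not isolated)
Conditions: DMDO (1.1 equiv), CH2Cl2/acetone, −78 °C; then Zn(OTf)2 (5 mol %), −78 to −20 °C
Reagents that add atoms: dimethyldioxirane, CC1(C)OO1
Why: DMDO epoxidises the enol ether on the face opposite the pseudo-axial C4 aryl, and Meinwald-type opening to the aryl-stabilised oxocarbenium ion is followed by a suprafacial 1,2-hydride shift from C3 to C2 on the aryl-bearing face, which gives the 3-ketone and sets C2 as R (2-aryl trans to 4-aryl) without base.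

**Step 14**
Reactants: 28 (2,4-trans flavan-3-one dimer)
Product: 29 (2R,3S,4R)-4-[(2S,3R)-3-hydroxy-2-{3,4-bis(MBnO)phenyl}-5,7-bis(MBnO)chroman-8-yl]-2-{3,4-bis(MBnO)phenyl}-5,7-bis(MBnO)chroman-3-ol
Conditions: NaBH4 (2 equiv), CeCl3·7H2O (1 equiv), MeOH/THF, −78 °C
Reagents that add atoms: none
Why: Luche reduction delivers hydride axially from the face opposite the pseudo-axial C4 aryl, so the new 3-OH is cis to the 4-aryl and trans to the 2-aryl (C3 = S, 2,3-trans-3,4-cis), and the cold, weakly basic medium avoids epimerisation of the ketone.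

**Step 15**
Reactants: 29 (dimer diol)
Product: 30 (2R,3S,4S)-8-bromo-4-[(2S,3R)-3-hydroxy-2-{3,4-bis(MBnO)phenyl}-5,7-bis(MBnO)chroman-8-yl]-2-{3,4-bis(MBnO)phenyl}-5,7-bis(MBnO)chroman-3-ol
Conditions: NBS (1.0 equiv), CH2Cl2, −78 to −40 °C, dark
Reagents that add atoms: N-bromosuccinimide, O=C1CCC(=O)N1Br
Why: Electrophilic aromatic bromination selects C8 of the upper unit, which is flanked by only one benzylic ether whereas both C6 positions lie between two, and no stereocentre is touched (the C4 descriptor changes to S by priority only).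

**Step 16**
Reactants: 22 2-{3,4,5-tris[(4-methylbenzyl)oxy]phenyl}-5,7-bis[(4-methylbenzyl)oxy]-4H-chromene (2 equiv); 30 (bromo dimer)
Product: 31 trimer flav-2-ene: (4S)-2-{3,4,5-tris(MBnO)phenyl}-5,7-bis(MBnO)-4H-chromen-4-yl bound through C4 to C8 of the upper unit of 29
Conditions: NiBr2·glyme (10 mol %), L (12 mol %, of the appropriate hand for 31), Ir[dF(CF3)ppy]2(dtbbpy)PF6 (2 mol %), K2HPO4 (2 equiv), PhH/MeCN (2:1), blue LEDs, 25 °C
Reagents that add atoms: none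
Why: Proposed new method: the same flav-4-yl radical/nickel C–H arylation as in step 12, here with 22 and the antipodal ligand so that the aryl group is delivered to the α face of C4 (4S), the closest known reaction type being the one named in step 12, and the remaining C4–H of the product is held in the ring plane by the pseudo-axial aryl and is not abstracted again.

**Step 17**
Reactants: 31 (trimer flav-2-ene)
Product: 33 trideca-O-(4-methylbenzyl) gallocatechin-(4α→8)-catechin-(4β→8)-ent-catechin, via C3 borane adduct 32 (not isolated)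
Conditions: BH3·THF (6 equiv), THF, 0 °C to rt; then NaOH, H2O2, 0 °C
Reagents that add atoms: hydrogen peroxide, OO
Why: Hydroboration–oxidation of the enol ether adds H (C2) and B (C3) syn from the face opposite the C4 aryl, which sets C2 as R and C3 as S (2,3-trans-3,4-trans) with retention in the oxidation.

**Step 18**
Reactants: 33 (tridecakis(4-methylbenzyl) ether)
Product: 34 gallocatechin-(4α→8)-catechin-(4β→8)-ent-catechin (target)
Conditions: H2 (1 atm), Pd(OH)2/C, THF/MeOH/H2O, rt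
Reagents that add atoms: none
Why: Neutral hydrogenolysis cleaves all thirteen benzylic aryl ethers without touching the acid-labile interflavan bonds or any stereocentre.

**Compound list**

1 | resorcinol | Oc1cccc(O)c1 | starting material
2 | 1,3-bis[(4-methylbenzyl)oxy]benzene | Cc1ccc(COc2cccc(OCc3ccc(C)cc3)c2)cc1 | intermediate
3 | 2-{3,5-bis(MBnO)phenyl}-4,4,5,5-tetramethyl-1,3,2-dioxaborolane | CC1(C)OB(OC1(C)C)c1cc(OCc2ccc(C)cc2)cc(OCc2ccc(C)cc2)c1 | intermediate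
4 | 3,5-bis(MBnO)phenol | Oc1cc(OCc2ccc(C)cc2)cc(OCc2ccc(C)cc2)c1 | intermediate
5 | ethyl propiolate | CCOC(=O)C#C | starting material
6 | 5,7-bis(MBnO)-2H-chromen-2-one | O=C1C=Cc2c(OCc3ccc(C)cc3)cc(OCc3ccc(C)cc3)cc2O1 | intermediate
7 | catechol | Oc1ccccc1O | starting material
8 | 1,2-bis(MBnO)benzene | Cc1ccc(COc2ccccc2OCc2ccc(C)cc2)cc1 | intermediate
9 | 4-bromo-1,2-bis(MBnO)benzene | Cc1ccc(COc2ccc(Br)cc2OCc2ccc(C)cc2)cc1 | intermediate
10 | {3,4-bis(MBnO)phenyl}lithium | [Li]c1ccc(OCc2ccc(C)cc2)c(OCc2ccc(C)cc2)c1 | intermediate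
11 | lithium 2-{3,4-bis(MBnO)phenyl}-5,7-bis(MBnO)-2H-chromen-2-olate | [Li+].[O-]C1(C=Cc2c(OCc3ccc(C)cc3)cc(OCc3ccc(C)cc3)cc2O1)c1ccc(OCc2ccc(C)cc2)c(OCc2ccc(C)cc2)c1 | intermediate
12 | 2-{3,4-bis(MBnO)phenyl}-5,7-bis(MBnO)chromenylium tetrafluoroborate | F[B-](F)(F)F.c1(-c2ccc(OCc3ccc(C)cc3)c(OCc3ccc(C)cc3)c2)ccc2c(OCc3ccc(C)cc3)cc(OCc3ccc(C)cc3)cc2[o+]1 | intermediate
13 | 2-{3,4-bis(MBnO)phenyl}-5,7-bis(MBnO)-4H-chromene (achiral flav-2-ene) | C1(c2ccc(OCc3ccc(C)cc3)c(OCc3ccc(C)cc3)c2)=CCc2c(OCc3ccc(C)cc3)cc(OCc3ccc(C)cc3)cc2O1 | intermediate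
14 | {2,6-bis(MBnO)phenyl}lithium | [Li]c1c(OCc2ccc(C)cc2)cccc1OCc1ccc(C)cc1 | intermediate
15 | dimethyl {2,6-bis(MBnO)phenyl}boronate | COB(OC)c1c(OCc2ccc(C)cc2)cccc1OCc1ccc(C)cc1 | intermediate
16 | 2,6-bis(MBnO)phenol | Oc1c(OCc2ccc(C)cc2)cccc1OCc1ccc(C)cc1 | intermediate
17 | 4-bromo-2,6-bis(MBnO)phenol | Oc1c(OCc2ccc(C)cc2)cc(Br)cc1OCc1ccc(C)cc1 | intermediate
18 | 5-bromo-1,2,3-tris(MBnO)benzene | Brc1cc(OCc2ccc(C)cc2)c(OCc2ccc(C)cc2)c(OCc2ccc(C)cc2)c1 | intermediate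
19 | {3,4,5-tris(MBnO)phenyl}lithium | [Li]c1cc(OCc2ccc(C)cc2)c(OCc2ccc(C)cc2)c(OCc2ccc(C)cc2)c1 | intermediate
20 | lithium 2-{3,4,5-tris(MBnO)phenyl}-5,7-bis(MBnO)-2H-chromen-2-olate | [Li+].[O-]C1(C=Cc2c(OCc3ccc(C)cc3)cc(OCc3ccc(C)cc3)cc2O1)c1cc(OCc2ccc(C)cc2)c(OCc2ccc(C)cc2)c(OCc2ccc(C)cc2)c1 | intermediate
21 | 2-{3,4,5-tris(MBnO)phenyl}-5,7-bis(MBnO)chromenylium tetrafluoroborate | F[B-](F)(F)F.c1(-c2cc(OCc3ccc(C)cc3)c(OCc3ccc(C)cc3)c(OCc3ccc(C)cc3)c2)ccc2c(OCc3ccc(C)cc3)cc(OCc3ccc(C)cc3)cc2[o+]1 | intermediate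
22 | 2-{3,4,5-tris(MBnO)phenyl}-5,7-bis(MBnO)-4H-chromene (achiral flav-2-ene) | C1(c2cc(OCc3ccc(C)cc3)c(OCc3ccc(C)cc3)c(OCc3ccc(C)cc3)c2)=CCc2c(OCc3ccc(C)cc3)cc(OCc3ccc(C)cc3)cc2O1 | intermediate
23 | flavan-3-yl(isopinocampheyl)borane: boron on C3 trans to the 2-aryl group of the (2R)-flavan, isopinocampheyl from (−)-α-pinene | c1c(OCc3ccc(C)cc3)cc(OCc3ccc(C)cc3)c2c1O[C@@H](c1ccc(OCc3ccc(C)cc3)c(OCc3ccc(C)cc3)c1)[C@H](B[C@H]4C[C@H]5C[C@@H]([C@@H]4C)C5(C)C)C2 | intermediate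
24 | (2S,3R)-2-{3,4-bis(MBnO)phenyl}-5,7-bis(MBnO)chroman-3-ol (tetra-O-MBn ent-catechin) | c1c(OCc3ccc(C)cc3)cc(OCc3ccc(C)cc3)c2c1O[C@@H](c1ccc(OCc3ccc(C)cc3)c(OCc3ccc(C)cc3)c1)[C@H](O)C2 | intermediate
25 | (2S,3R)-8-bromo-2-{3,4-bis(MBnO)phenyl}-5,7-bis(MBnO)chroman-3-ol | Brc1c(OCc3ccc(C)cc3)cc(OCc3ccc(C)cc3)c2c1O[C@@H](c1ccc(OCc3ccc(C)cc3)c(OCc3ccc(C)cc3)c1)[C@H](O)C2 | intermediate
26 | (2S,3R)-8-[(4R)-2-{3,4-bis(MBnO)phenyl}-5,7-bis(MBnO)-4H-chromen-4-yl]-2-{3,4-bis(MBnO)phenyl}-5,7-bis(MBnO)chroman-3-ol (lower unit on the β face of upper C4) | c1c(OCc3ccc(C)cc3)cc(OCc3ccc(C)cc3)c2c1OC(c1ccc(OCc3ccc(C)cc3)c(OCc3ccc(C)cc3)c1)=C[C@H]2c1c(OCc3ccc(C)cc3)cc(OCc3ccc(C)cc3)c2c1O[C@@H](c1ccc(OCc3ccc(C)cc3)c(OCc3ccc(C)cc3)c1)[C@H](O)C2 | intermediate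
27 | 2,3-epoxide of 26, oxirane oxygen on the face opposite the C4 aryl (2-aryl and C3–H on the aryl face) | c1c(OCc3ccc(C)cc3)cc(OCc3ccc(C)cc3)c2c1O[C@]4(c1ccc(OCc3ccc(C)cc3)c(OCc3ccc(C)cc3)c1)O[C@@H]4[C@H]2c1c(OCc3ccc(C)cc3)cc(OCc3ccc(C)cc3)c2c1O[C@@H](c1ccc(OCc3ccc(C)cc3)c(OCc3ccc(C)cc3)c1)[C@H](O)C2 | intermediate
28 | (2R,4R)-4-[(2S,3R)-3-hydroxy-2-{3,4-bis(MBnO)phenyl}-5,7-bis(MBnO)chroman-8-yl]-2-{3,4-bis(MBnO)phenyl}-5,7-bis(MBnO)chroman-3-one (2-aryl and 4-aryl trans) | c1c(OCc3ccc(C)cc3)cc(OCc3ccc(C)cc3)c2c1O[C@H](c1ccc(OCc3ccc(C)cc3)c(OCc3ccc(C)cc3)c1)C(=O)[C@H]2c1c(OCc3ccc(C)cc3)cc(OCc3ccc(C)cc3)c2c1O[C@@H](c1ccc(OCc3ccc(C)cc3)c(OCc3ccc(C)cc3)c1)[C@H](O)C2 | intermediate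
29 | octa-O-MBn catechin-(4β→8)-ent-catechin: upper unit (2R,3S,4R) with 2,3-trans-3,4-cis, lower unit (2S,3R) | c1c(OCc3ccc(C)cc3)cc(OCc3ccc(C)cc3)c2c1O[C@H](c1ccc(OCc3ccc(C)cc3)c(OCc3ccc(C)cc3)c1)[C@@H](O)[C@H]2c1c(OCc3ccc(C)cc3)cc(OCc3ccc(C)cc3)c2c1O[C@@H](c1ccc(OCc3ccc(C)cc3)c(OCc3ccc(C)cc3)c1)[C@H](O)C2 | intermediate
30 | 8-bromo derivative of 29 at the upper unit: upper unit (2R,3S,4S; same geometry as 29, descriptor changed by priority), lower unit (2S,3R) | Brc1c(OCc3ccc(C)cc3)cc(OCc3ccc(C)cc3)c2c1O[C@H](c1ccc(OCc3ccc(C)cc3)c(OCc3ccc(C)cc3)c1)[C@@H](O)[C@H]2c1c(OCc3ccc(C)cc3)cc(OCc3ccc(C)cc3)c2c1O[C@@H](c1ccc(OCc3ccc(C)cc3)c(OCc3ccc(C)cc3)c1)[C@H](O)C2 | intermediate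
31 | trimer flav-2-ene: top unit (4S)-2-{3,4,5-tris(MBnO)phenyl}-5,7-bis(MBnO)-4H-chromen-4-yl (middle unit on the α face of C4) on C8 of the middle unit; middle (2R,3S,4S), bottom (2S,3R) | c1(OCc3ccc(C)cc3)cc(OCc3ccc(C)cc3)c2c(c1)OC(c1cc(OCc3ccc(C)cc3)c(OCc3ccc(C)cc3)c(OCc3ccc(C)cc3)c1)=C[C@@H]2c1c(OCc3ccc(C)cc3)cc(OCc3ccc(C)cc3)c2c1O[C@H](c1ccc(OCc3ccc(C)cc3)c(OCc3ccc(C)cc3)c1)[C@@H](O)[C@H]2c1c(OCc3ccc(C)cc3)cc(OCc3ccc(C)cc3)c2c1O[C@@H](c1ccc(OCc3ccc(C)cc3)c(OCc3ccc(C)cc3)c1)[C@H](O)C2 | intermediate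
32 | C3 borane adduct of 31 (drawn as the monoalkylborane; boron on the face opposite the top C4 aryl) | c1(OCc3ccc(C)cc3)cc(OCc3ccc(C)cc3)c2c(c1)O[C@H](c1cc(OCc3ccc(C)cc3)c(OCc3ccc(C)cc3)c(OCc3ccc(C)cc3)c1)[C@@H](B)[C@@H]2c1c(OCc3ccc(C)cc3)cc(OCc3ccc(C)cc3)c2c1O[C@H](c1ccc(OCc3ccc(C)cc3)c(OCc3ccc(C)cc3)c1)[C@@H](O)[C@H]2c1c(OCc3ccc(C)cc3)cc(OCc3ccc(C)cc3)c2c1O[C@@H](c1ccc(OCc3ccc(C)cc3)c(OCc3ccc(C)cc3)c1)[C@H](O)C2 | intermediate
33 | trideca-O-MBn gallocatechin-(4α→8)-catechin-(4β→8)-ent-catechin: top (2R,3S,4S), middle (2R,3S,4S), bottom (2S,3R) | c1(OCc3ccc(C)cc3)cc(OCc3ccc(C)cc3)c2c(c1)O[C@H](c1cc(OCc3ccc(C)cc3)c(OCc3ccc(C)cc3)c(OCc3ccc(C)cc3)c1)[C@@H](O)[C@@H]2c1c(OCc3ccc(C)cc3)cc(OCc3ccc(C)cc3)c2c1O[C@H](c1ccc(OCc3ccc(C)cc3)c(OCc3ccc(C)cc3)c1)[C@@H](O)[C@H]2c1c(OCc3ccc(C)cc3)cc(OCc3ccc(C)cc3)c2c1O[C@@H](c1ccc(OCc3ccc(C)cc3)c(OCc3ccc(C)cc3)c1)[C@H](O)C2 | intermediate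
34 | gallocatechin-(4α→8)-catechin-(4β→8)-ent-catechin: top (2R,3S,4S) 2,3-trans-3,4-trans, middle (2R,3S,4S) 2,3-trans-3,4-cis, bottom (2S,3R) | Oc1cc(O)c2c(c1)O[C@H](c1cc(O)c(O)c(O)c1)[C@@H](O)[C@@H]2c1c(O)cc(O)c2c1O[C@H](c1ccc(O)c(O)c1)[C@@H](O)[C@H]2c1c(O)cc(O)c2c1O[C@@H](c1ccc(O)c(O)c1)[C@H](O)C2 | target

**Step count and risk**

Total: 18 steps. Longest linear sequence: 13 steps (1, 2, 3, 6, 10, 11, 12, 13, 14, 15, 16, 17, 18).

Most likely to fail:

Step 12 (first nickel/photoredox C4–H arylation). The aryl bromide is di-ortho-oxygenated, the flav-4-yl radical can dimerise, and the ligand has to override any bias from the chiral bromide. Fallback, setting out from 12 (taken from the step 6 flask before the Hantzsch ester is added) and 24, and returning at 26: the flavylium salt 12 is a two-electron electrophile at C4, and 24 (1.5 equiv, so step 11 is not needed for this branch) adds through its nucleophilic C8 in CH2Cl2 at −40 °C with 2,6-di-tert-butylpyridine and a chiral BINOL phosphate as counter-anion, the classical Friedel–Crafts-type addition of a phloroglucinol-type arene to a flavylium ion. This gives 26 together with the (4S) epimer of 26 F1; chromatography on triethylamine-washed silica gives 26, which goes on to step 13.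

Step 13 (epoxidation and 1,2-hydride shift). The oxocarbenium ion may be trapped or ring-contract instead of accepting the hydride. Fallback, setting out from 26 and returning at 28: 26 is silylated (Et3SiCl, imidazole, DMF) to the triethylsilyl ether F2; BH3·THF adds from the face opposite the C4 aryl to give the C3 borane adduct F3, which NaBO3·4H2O oxidises to the all-trans alcohol F4 (upper unit 2S,3R,4R). Dess–Martin periodinane gives the 2,4-cis ketone F5, and DBU (0.2 equiv, CH2Cl2, 0 °C) epimerises the stereoelectronically aligned C2–H to give the 2,4-trans ketone F6; the C4–H is held in the ring plane by the pseudo-axial aryl and should not enolise. AcOH/THF/H2O removes the silyl group and gives 28.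

Step 16 (second C4–H arylation, with the more hindered dimer bromide 30). Fallback, setting out from 22 and 29 and returning at 33, so that steps 15 to 17 are not needed: 22 is hydroborated with IpcBH2 from (+)-α-pinene to the isopinocampheylborane adduct F7 and oxidised (NaOH, H2O2) to the (2R,3S) alcohol F8. DDQ with 2-ethoxyethanol (CH2Cl2, 0 °C, short contact to spare the 4-methylbenzyl ethers) gives the C4 ether F9. TMSOTf (cat.) in CH2Cl2 at −78 °C with 29 (3 equiv) as nucleophile then gives 33 directly by cationic Friedel–Crafts coupling, with the 4→8 regiochemistry and 3,4-trans selectivity known for catechin-type C4 cations.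

**Further compounds**

F1 | step 12 | (2S,3R)-8-[(4S)-2-{3,4-bis(MBnO)phenyl}-5,7-bis(MBnO)-4H-chromen-4-yl]-2-{3,4-bis(MBnO)phenyl}-5,7-bis(MBnO)chroman-3-ol (C4 epimer of 26) | c1c(OCc3ccc(C)cc3)cc(OCc3ccc(C)cc3)c2c1OC(c1ccc(OCc3ccc(C)cc3)c(OCc3ccc(C)cc3)c1)=C[C@@H]2c1c(OCc3ccc(C)cc3)cc(OCc3ccc(C)cc3)c2c1O[C@@H](c1ccc(OCc3ccc(C)cc3)c(OCc3ccc(C)cc3)c1)[C@H](O)C2
F2 | step 13 | triethylsilyl ether of 26 at the lower 3-OH | c1c(OCc3ccc(C)cc3)cc(OCc3ccc(C)cc3)c2c1OC(c1ccc(OCc3ccc(C)cc3)c(OCc3ccc(C)cc3)c1)=C[C@H]2c1c(OCc3ccc(C)cc3)cc(OCc3ccc(C)cc3)c2c1O[C@@H](c1ccc(OCc3ccc(C)cc3)c(OCc3ccc(C)cc3)c1)[C@H](O[Si](CC)(CC)CC)C2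
F3 | step 13 | C3 borane adduct of F2 (boron and C2–H on the face opposite the C4 aryl; drawn as the monoalkylborane) | c1c(OCc3ccc(C)cc3)cc(OCc3ccc(C)cc3)c2c1O[C@@H](c1ccc(OCc3ccc(C)cc3)c(OCc3ccc(C)cc3)c1)[C@H](B)[C@H]2c1c(OCc3ccc(C)cc3)cc(OCc3ccc(C)cc3)c2c1O[C@@H](c1ccc(OCc3ccc(C)cc3)c(OCc3ccc(C)cc3)c1)[C@H](O[Si](CC)(CC)CC)C2
F4 | step 13 | all-trans alcohol: upper unit (2S,3R,4R)-flavan-3-ol, lower unit (2S,3R) 3-O-triethylsilyl | c1c(OCc3ccc(C)cc3)cc(OCc3ccc(C)cc3)c2c1O[C@@H](c1ccc(OCc3ccc(C)cc3)c(OCc3ccc(C)cc3)c1)[C@H](O)[C@H]2c1c(OCc3ccc(C)cc3)cc(OCc3ccc(C)cc3)c2c1O[C@@H](c1ccc(OCc3ccc(C)cc3)c(OCc3ccc(C)cc3)c1)[C@H](O[Si](CC)(CC)CC)C2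
F5 | step 13 | 2,4-cis ketone: upper unit (2S,4R)-flavan-3-one, lower unit 3-O-triethylsilyl | c1c(OCc3ccc(C)cc3)cc(OCc3ccc(C)cc3)c2c1O[C@@H](c1ccc(OCc3ccc(C)cc3)c(OCc3ccc(C)cc3)c1)C(=O)[C@H]2c1c(OCc3ccc(C)cc3)cc(OCc3ccc(C)cc3)c2c1O[C@@H](c1ccc(OCc3ccc(C)cc3)c(OCc3ccc(C)cc3)c1)[C@H](O[Si](CC)(CC)CC)C2
F6 | step 13 | 2,4-trans ketone: upper unit (2R,4R)-flavan-3-one, lower unit 3-O-triethylsilyl (silyl ether of 28) | c1c(OCc3ccc(C)cc3)cc(OCc3ccc(C)cc3)c2c1O[C@H](c1ccc(OCc3ccc(C)cc3)c(OCc3ccc(C)cc3)c1)C(=O)[C@H]2c1c(OCc3ccc(C)cc3)cc(OCc3ccc(C)cc3)c2c1O[C@@H](c1ccc(OCc3ccc(C)cc3)c(OCc3ccc(C)cc3)c1)[C@H](O[Si](CC)(CC)CC)C2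
F7 | step 16 | flavan-3-yl(isopinocampheyl)borane from 22: boron on C3 trans to the 2-aryl group of the (2S)-flavan, isopinocampheyl from (+)-α-pinene | c1c(OCc3ccc(C)cc3)cc(OCc3ccc(C)cc3)c2c1O[C@H](c1cc(OCc3ccc(C)cc3)c(OCc3ccc(C)cc3)c(OCc3ccc(C)cc3)c1)[C@@H](B[C@@H]4C[C@@H]5C[C@H]([C@H]4C)C5(C)C)C2
F8 | step 16 | (2R,3S)-2-{3,4,5-tris(MBnO)phenyl}-5,7-bis(MBnO)chroman-3-ol (penta-O-MBn gallocatechin) | c1c(OCc3ccc(C)cc3)cc(OCc3ccc(C)cc3)c2c1O[C@H](c1cc(OCc3ccc(C)cc3)c(OCc3ccc(C)cc3)c(OCc3ccc(C)cc3)c1)[C@@H](O)C2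
F9 | step 16 | (2R,3S,4S)-4-(2-ethoxyethoxy)-2-{3,4,5-tris(MBnO)phenyl}-5,7-bis(MBnO)chroman-3-ol | c1c(OCc3ccc(C)cc3)cc(OCc3ccc(C)cc3)c2c1O[C@H](c1cc(OCc3ccc(C)cc3)c(OCc3ccc(C)cc3)c(OCc3ccc(C)cc3)c1)[C@@H](O)[C@H]2OCCOCC
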